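**Retrosynthetic overview**
- Target ⇒ (acetonide and TMS removal) ⇒ C7=C8 from an anti-selective boron aldol between a 2-bromo-4-silyloxycyclopentenone and a C1–C7 acetonide aldehyde, followed by stereospecific anti-dehydration to the 7Z alkene.
- Aldehyde ⇐ 2-deoxy-L-ribose: sugar C3/C4 become C5/C6, a stabilised Wittig adds C1–C2, sugar C5 is oxidised to the C7 aldehyde.
- Bromo enone ⇐ hydroxy enone (nucleophilic epoxidation, then HBr) ⇐ 1,3-carbonyl transposition of (R)-4-silyloxycyclopentenone after an acetate aldol addition (sets C12) and a Z-Wittig with a leaf-alcohol-derived ylide.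
- Rings: the cyclopentene ring is bought; no carbocycle is built. Only a temporary dioxolane (step 1) and oxirane (step 14) are formed.

Assumption: 2-deoxy-L-ribose and (R)-4-(tert-butyldimethylsilyloxy)cyclopent-2-enone are taken as purchasable chiral-pool building blocks; prostanoid numbering (C1 = ester carbon, ring = C8–C12) is used in the comments.

**Route**

Step 1
Reactants: 1 2-deoxy-L-ribose
Product: 2 2-deoxy-3,4-O-isopropylidene-L-erythro-pentopyranose (anomer mixture)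
Conditions: 2-methoxypropene (1.3 equiv), PPTS (cat.), EtOAc, 0 °C → rt
Reagents that add atoms: 2-methoxypropene, C=C(C)OC
Why: Kinetic acetonide formation takes the cis-3,4-diol of the pyranose and leaves the lactol free; the sugar's 3R,4S centres (future C5, C6) are untouched.

Step 2
Reactants: 2 2-deoxy-3,4-O-isopropylidene-L-erythro-pentopyranose; 3 methyl (triphenylphosphoranylidene)acetate
Product: 4 methyl (2E)-4-[(4R,5S)-5-(hydroxymethyl)-2,2-dimethyl-1,3-dioxolan-4-yl]but-2-enoate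
Conditions: PhCO2H (cat.), THF, reflux
Reagents that add atoms: none
Why: Wittig olefination of the open-chain aldehyde tautomer with a stabilised ylide gives the E-enoate and releases the primary C7 hydroxyl.

Step 3
Reactants: 4 methyl (2E)-4-[(4R,5S)-5-(hydroxymethyl)-2,2-dimethyl-1,3-dioxolan-4-yl]but-2-enoate
Product: 5 methyl 4-[(4R,5S)-5-(hydroxymethyl)-2,2-dimethyl-1,3-dioxolan-4-yl]butanoate
Conditions: H2 (1 atm), 10% Pd/C, EtOAc, rt
Reagents that add atoms: none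
Why: Catalytic hydrogenation saturates the enoate without touching acetonide, ester or stereocentres.

Step 4
Reactants: 5 methyl 4-[(4R,5S)-5-(hydroxymethyl)-2,2-dimethyl-1,3-dioxolan-4-yl]butanoate
Product: 6 methyl 4-[(4R,5R)-5-formyl-2,2-dimethyl-1,3-dioxolan-4-yl]butanoate
Conditions: Dess–Martin periodinane (1.3 equiv), pyridine, CH2Cl2, 0 °C → rt; used at once
Reagents that add atoms: none
Why: Dess–Martin oxidation gives the α-alkoxy aldehyde under near-neutral conditions, which avoids epimerisation of the cis-dioxolane.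

Step 5
Reactants: 7 (3Z)-hex-3-en-1-ol
Product: 8 (3Z)-1-bromohex-3-ene
Conditions: CBr4, PPh3, CH2Cl2, 0 °C
Reagents that add atoms: carbon tetrabromide, BrC(Br)(Br)Br
Why: Appel bromination of the primary alcohol proceeds without touching the Z-alkene.

Step 6
Reactants: 8 (3Z)-1-bromohex-3-ene
Product: 9 [(3Z)-hex-3-en-1-yl]triphenylphosphonium bromide
Conditions: PPh3, MeCN, reflux
Reagents that add atoms: triphenylphosphine, c1ccc(cc1)P(c1ccccc1)c1ccccc1
Why: SN2 quaternisation of a primary bromide gives the Wittig salt.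

Step 7
Reactants: 10 (4R)-4-[(tert-butyldimethylsilyl)oxy]cyclopent-2-en-1-one; 11 ethyl acetate
Product: 13 ethyl 2-[(1R,4R)-4-[(tert-butyldimethylsilyl)oxy]-1-hydroxycyclopent-2-en-1-yl]acetate, via ethyl lithioacetate 12 (not isolated)
Conditions: LDA (1.15 equiv), THF, −78 °C, 11; then 10, −78 °C, 45 min; AcOH/THF quench at −78 °C
Reagents that add atoms: none
Why: Aldol addition of the lithium ester enolate is kinetically 1,2 and occurs on the carbonyl face opposite the silyloxy group (OH cis to OTBS), which fixes the future C12 centre; the minor epimer is removed by chromatography.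

Step 8
Reactants: 13 ethyl 2-[(1R,4R)-4-[(tert-butyldimethylsilyl)oxy]-1-hydroxycyclopent-2-en-1-yl]acetate
Product: 14 ethyl 2-[(1R,4R)-4-[(tert-butyldimethylsilyl)oxy]-1-[(triethylsilyl)oxy]cyclopent-2-en-1-yl]acetate
Conditions: TESOTf, 2,6-lutidine, CH2Cl2, −78 → 0 °C
Reagents that add atoms: triethylsilyl trifluoromethanesulfonate, CC[Si](CC)(CC)OS(=O)(=O)C(F)(F)F
Why: Silyl triflate silylation caps the tertiary alcohol so that the later β-oxy aldehyde cannot undergo retro-aldol cleavage.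

Step 9
Reactants: 14 ethyl 2-[(1R,4R)-4-[(tert-butyldimethylsilyl)oxy]-1-[(triethylsilyl)oxy]cyclopent-2-en-1-yl]acetate
Product: 15 2-[(1S,4R)-4-[(tert-butyldimethylsilyl)oxy]-1-[(triethylsilyl)oxy]cyclopent-2-en-1-yl]ethan-1-ol
Conditions: DIBAL-H (2.5 equiv), CH2Cl2, −78 → 0 °C; Rochelle salt work-up
Reagents that add atoms: none
Why: Full DIBAL reduction of the ester to the primary alcohol is more dependable than stopping at the aldehyde; the descriptor changes only through CIP priority.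

Step 10
Reactants: 15 2-[(1S,4R)-4-[(tert-butyldimethylsilyl)oxy]-1-[(triethylsilyl)oxy]cyclopent-2-en-1-yl]ethan-1-ol
Product: 16 2-[(1R,4R)-4-[(tert-butyldimethylsilyl)oxy]-1-[(triethylsilyl)oxy]cyclopent-2-en-1-yl]acetaldehyde
Conditions: Dess–Martin periodinane, pyridine, CH2Cl2, 0 °C → rt
Reagents that add atoms: none
Why: Dess–Martin oxidation gives the β-silyloxy aldehyde without acid or strong base.

Step 11
Reactants: 16 2-[(1R,4R)-4-[(tert-butyldimethylsilyl)oxy]-1-[(triethylsilyl)oxy]cyclopent-2-en-1-yl]acetaldehyde; 9 [(3Z)-hex-3-en-1-yl]triphenylphosphonium bromide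
Product: 18 tert-butyl({(1R,4S)-4-[(2Z,5Z)-octa-2,5-dien-1-yl]-4-[(triethylsilyl)oxy]cyclopent-2-en-1-yl}oxy)dimethylsilane, via (3Z)-hex-3-enylidene(triphenyl)phosphorane 17 (not isolated)
Conditions: 9, NaHMDS, THF, −78 → 0 °C; then 16, −78 °C → rt
Reagents that add atoms: none
Why: Salt-free Wittig reaction of a non-stabilised ylide gives the new C14=C15 bond Z, while the C17=C18 Z-alkene comes unchanged from leaf alcohol.

Step 12
Reactants: 18 tert-butyl({(1R,4S)-4-[(2Z,5Z)-octa-2,5-dien-1-yl]-4-[(triethylsilyl)oxy]cyclopent-2-en-1-yl}oxy)dimethylsilane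
Product: 19 (1S,4R)-1-[(2Z,5Z)-octa-2,5-dien-1-yl]cyclopent-2-ene-1,4-diol
Conditions: TBAF (2.5 equiv), THF, 0 °C → rt; aqueous work-up
Reagents that add atoms: none
Why: Fluoride desilylation removes both silyl ethers under non-acidic conditions, which the tertiary allylic carbinol tolerates.

Step 13
Reactants: 19 (1S,4R)-1-[(2Z,5Z)-octa-2,5-dien-1-yl]cyclopent-2-ene-1,4-diol
Product: 20 (4S)-4-hydroxy-4-[(2Z,5Z)-octa-2,5-dien-1-yl]cyclopent-2-en-1-one
Conditions: activated MnO2 (excess), CH2Cl2, rt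
Reagents that add atoms: none
Why: Allylic oxidation can only take the secondary carbinol and completes the 1,3-carbonyl transposition; the control centre is erased after having set C12.

Step 14
Reactants: 20 (4S)-4-hydroxy-4-[(2Z,5Z)-octa-2,5-dien-1-yl]cyclopent-2-en-1-one
Product: 21 (1S,4S,5R)-4-hydroxy-4-[(2Z,5Z)-octa-2,5-dien-1-yl]-6-oxabicyclo[3.1.0]hexan-2-one
Conditions: t-BuOOH (decane), DBU, CH2Cl2, 0 °C → rt
Reagents that add atoms: tert-butyl hydroperoxide, CC(C)(C)OO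
Why: Weitz–Scheffer nucleophilic epoxidation attacks only the electron-poor enone C=C and not the skipped diene; the oxirane centres (drawn cis to OH) are lost again in step 15.

Step 15
Reactants: 21 (1S,4S,5R)-4-hydroxy-4-[(2Z,5Z)-octa-2,5-dien-1-yl]-6-oxabicyclo[3.1.0]hexan-2-one
Product: 23 (4S)-2-bromo-4-hydroxy-4-[(2Z,5Z)-octa-2,5-dien-1-yl]cyclopent-2-en-1-one, via trans-bromohydrin 22 (not isolated)
Conditions: 48% aq HBr (1.5 equiv), acetone, 0 °C → rt
Reagents that add atoms: hydrogen bromide, Br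
Why: Acid-mediated epoxide opening by bromide at the α-carbon (SN2 next to C=O, away from the quaternary centre) and dehydration of the β-hydroxy ketone give the α-bromo enone, as in the epoxide route to 4-halo-3-keto steroids.

Step 16
Reactants: 23 (4S)-2-bromo-4-hydroxy-4-[(2Z,5Z)-octa-2,5-dien-1-yl]cyclopent-2-en-1-one
Product: 24 (4S)-2-bromo-4-[(2Z,5Z)-octa-2,5-dien-1-yl]-4-[(trimethylsilyl)oxy]cyclopent-2-en-1-one
Conditions: N-(trimethylsilyl)imidazole, CH2Cl2, rt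
Reagents that add atoms: N-(trimethylsilyl)imidazole, C[Si](C)(C)n1ccnc1
Why: Silylation of the tertiary alcohol under neutral conditions protects it from the enolisation and dehydration reagents that follow.

Step 17
Reactants: 24 (4S)-2-bromo-4-[(2Z,5Z)-octa-2,5-dien-1-yl]-4-[(trimethylsilyl)oxy]cyclopent-2-en-1-one; 6 methyl 4-[(4R,5R)-5-formyl-2,2-dimethyl-1,3-dioxolan-4-yl]butanoate
Product: 26 methyl 4-[(4R,5S)-5-{(R)-[(1R,5S)-3-bromo-5-[(2Z,5Z)-octa-2,5-dien-1-yl]-2-oxo-5-[(trimethylsilyl)oxy]cyclopent-3-en-1-yl](hydroxy)methyl}-2,2-dimethyl-1,3-dioxolan-4-yl]butanoate, via dicyclohexylboron dienolate 25 (not isolated)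
Conditions: Cy2BCl (1.4 equiv), Et3N (1.6 equiv), Et2O, −78 → 0 °C; then 6, −78 → −20 °C; MeOH, pH 7 buffer, 30% H2O2, 0 °C
Reagents that add atoms: none
Why: In this boron-mediated intermolecular aldol the ring-locked E(O)-enolate reacts through a Zimmerman–Traxler chair to give the 7,8-anti adduct; both new centres (drawn for attack syn to OTMS) disappear in step 18, so only their anti relationship matters.

Step 18
Reactants: 26 methyl 4-[(4R,5S)-5-{(R)-[(1R,5S)-3-bromo-5-[(2Z,5Z)-octa-2,5-dien-1-yl]-2-oxo-5-[(trimethylsilyl)oxy]cyclopent-3-en-1-yl](hydroxy)methyl}-2,2-dimethyl-1,3-dioxolan-4-yl]butanoate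
Product: 27 methyl 4-[(4R,5S)-5-{(Z)-[(5R)-3-bromo-5-[(2Z,5Z)-octa-2,5-dien-1-yl]-2-oxo-5-[(trimethylsilyl)oxy]cyclopent-3-en-1-ylidene]methyl}-2,2-dimethyl-1,3-dioxolan-4-yl]butanoate
Conditions: Martin sulfurane Ph2S[OC(CF3)2Ph]2 (2 equiv), CH2Cl2, 0 °C → rt
Reagents that add atoms: none
Why: Martin sulfurane dehydration is an anti-periplanar E2 elimination of the alkoxysulfonium, so the 7,8-anti aldol gives the 7Z alkylidene (C6 cis to the C9 carbonyl).

Step 19
Reactants: 27 methyl 4-[(4R,5S)-5-{(Z)-[(5R)-3-bromo-5-[(2Z,5Z)-octa-2,5-dien-1-yl]-2-oxo-5-[(trimethylsilyl)oxy]cyclopent-3-en-1-ylidene]methyl}-2,2-dimethyl-1,3-dioxolan-4-yl]butanoate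
Product: 28 methyl (5R,6S,7Z,12R,14Z,17Z)-10-bromo-5,6,12-trihydroxy-9-oxoprosta-7,10,14,17-tetraenoate (CNP0241880.1)
Conditions: CSA (0.2 equiv), MeOH, 0 °C → rt; NaHCO3 quench
Reagents that add atoms: none
Why: Acid-catalysed transketalisation and desilylation in methanol remove the acetonide and TMS ether; methanol as solvent keeps the methyl ester and suppresses δ-lactonisation, and no stereocentre is touched.

**Compound list**
1 | 2-deoxy-L-ribose (pyranose form, 3R,4S) | OC1C[C@@H](O)[C@@H](O)CO1 | starting material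
2 | 2-deoxy-3,4-O-isopropylidene-L-erythro-pentopyranose (anomer mixture) | OC1C[C@@H]2[C@H](CO1)OC(C)(C)O2 | intermediate
3 | methyl (triphenylphosphoranylidene)acetate | COC(=O)C=P(c1ccccc1)(c1ccccc1)c1ccccc1 | starting material
4 | methyl (2E)-4-[(4R,5S)-5-(hydroxymethyl)-2,2-dimethyl-1,3-dioxolan-4-yl]but-2-enoate | OC[C@@H]1OC(C)(C)O[C@@H]1C/C=C/C(=O)OC | intermediate
5 | methyl 4-[(4R,5S)-5-(hydroxymethyl)-2,2-dimethyl-1,3-dioxolan-4-yl]butanoate | OC[C@@H]1OC(C)(C)O[C@@H]1CCCC(=O)OC | intermediate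
6 | methyl 4-[(4R,5R)-5-formyl-2,2-dimethyl-1,3-dioxolan-4-yl]butanoate | O=C[C@@H]1OC(C)(C)O[C@@H]1CCCC(=O)OC | intermediate
7 | (3Z)-hex-3-en-1-ol | CC/C=C\CCO | starting material
8 | (3Z)-1-bromohex-3-ene | CC/C=C\CCBr | intermediate
9 | [(3Z)-hex-3-en-1-yl]triphenylphosphonium bromide | CC/C=C\CC[P+](c1ccccc1)(c1ccccc1)c1ccccc1.[Br-] | intermediate
10 | (4R)-4-[(tert-butyldimethylsilyl)oxy]cyclopent-2-en-1-one | O=C1C=C[C@H](O[Si](C)(C)C(C)(C)C)C1 | starting material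
11 | ethyl acetate | CCOC(C)=O | starting material
12 | ethyl lithioacetate (lithium enolate of 11) | C=C(O[Li])OCC | intermediate
13 | ethyl 2-[(1R,4R)-4-[(tert-butyldimethylsilyl)oxy]-1-hydroxycyclopent-2-en-1-yl]acetate (OH cis to OTBS) | CCOC(=O)C[C@@]1(O)C=C[C@H](O[Si](C)(C)C(C)(C)C)C1 | intermediate
14 | ethyl 2-[(1R,4R)-4-[(tert-butyldimethylsilyl)oxy]-1-[(triethylsilyl)oxy]cyclopent-2-en-1-yl]acetate | CCOC(=O)C[C@@]1(O[Si](CC)(CC)CC)C=C[C@H](O[Si](C)(C)C(C)(C)C)C1 | intermediate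
15 | 2-[(1S,4R)-4-[(tert-butyldimethylsilyl)oxy]-1-[(triethylsilyl)oxy]cyclopent-2-en-1-yl]ethan-1-ol | OCC[C@@]1(O[Si](CC)(CC)CC)C=C[C@H](O[Si](C)(C)C(C)(C)C)C1 | intermediate
16 | 2-[(1R,4R)-4-[(tert-butyldimethylsilyl)oxy]-1-[(triethylsilyl)oxy]cyclopent-2-en-1-yl]acetaldehyde | O=CC[C@@]1(O[Si](CC)(CC)CC)C=C[C@H](O[Si](C)(C)C(C)(C)C)C1 | intermediate
17 | (3Z)-hex-3-enylidene(triphenyl)phosphorane | CC/C=C\CC=P(c1ccccc1)(c1ccccc1)c1ccccc1 | intermediate
18 | tert-butyl({(1R,4S)-4-[(2Z,5Z)-octa-2,5-dien-1-yl]-4-[(triethylsilyl)oxy]cyclopent-2-en-1-yl}oxy)dimethylsilane | CC/C=C\C/C=C\C[C@@]1(O[Si](CC)(CC)CC)C=C[C@H](O[Si](C)(C)C(C)(C)C)C1 | intermediate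
19 | (1S,4R)-1-[(2Z,5Z)-octa-2,5-dien-1-yl]cyclopent-2-ene-1,4-diol | CC/C=C\C/C=C\C[C@@]1(O)C=C[C@H](O)C1 | intermediate
20 | (4S)-4-hydroxy-4-[(2Z,5Z)-octa-2,5-dien-1-yl]cyclopent-2-en-1-one | CC/C=C\C/C=C\C[C@@]1(O)C=CC(=O)C1 | intermediate
21 | (1S,4S,5R)-4-hydroxy-4-[(2Z,5Z)-octa-2,5-dien-1-yl]-6-oxabicyclo[3.1.0]hexan-2-one (oxirane cis to OH) | CC/C=C\C/C=C\C[C@@]1(O)[C@@H]2O[C@@H]2C(=O)C1 | intermediate
22 | (2R,3S,4S)-2-bromo-3,4-dihydroxy-4-[(2Z,5Z)-octa-2,5-dien-1-yl]cyclopentan-1-one (trans-bromohydrin) | CC/C=C\C/C=C\C[C@@]1(O)[C@H](O)[C@@H](Br)C(=O)C1 | intermediate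
23 | (4S)-2-bromo-4-hydroxy-4-[(2Z,5Z)-octa-2,5-dien-1-yl]cyclopent-2-en-1-one | CC/C=C\C/C=C\C[C@@]1(O)C=C(Br)C(=O)C1 | intermediate
24 | (4S)-2-bromo-4-[(2Z,5Z)-octa-2,5-dien-1-yl]-4-[(trimethylsilyl)oxy]cyclopent-2-en-1-one | CC/C=C\C/C=C\C[C@@]1(O[Si](C)(C)C)C=C(Br)C(=O)C1 | intermediate
25 | {[(3S)-5-bromo-3-[(2Z,5Z)-octa-2,5-dien-1-yl]-3-[(trimethylsilyl)oxy]cyclopenta-1,4-dien-1-yl]oxy}dicyclohexylborane (boron dienolate of 24) | CC/C=C\C/C=C\C[C@@]1(O[Si](C)(C)C)C=C(Br)C(OB(C2CCCCC2)C2CCCCC2)=C1 | intermediate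
26 | methyl 4-[(4R,5S)-5-{(R)-[(1R,5S)-3-bromo-5-[(2Z,5Z)-octa-2,5-dien-1-yl]-2-oxo-5-[(trimethylsilyl)oxy]cyclopent-3-en-1-yl](hydroxy)methyl}-2,2-dimethyl-1,3-dioxolan-4-yl]butanoate (7,8-anti aldol; prostanoid 5R,6S,7R,8R,12S) | CC/C=C\C/C=C\C[C@@]1(O[Si](C)(C)C)C=C(Br)C(=O)[C@@H]1[C@@H](O)[C@@H]2OC(C)(C)O[C@@H]2CCCC(=O)OC | intermediate
27 | methyl 4-[(4R,5S)-5-{(Z)-[(5R)-3-bromo-5-[(2Z,5Z)-octa-2,5-dien-1-yl]-2-oxo-5-[(trimethylsilyl)oxy]cyclopent-3-en-1-ylidene]methyl}-2,2-dimethyl-1,3-dioxolan-4-yl]butanoate | CC/C=C\C/C=C\C[C@@]1(O[Si](C)(C)C)C=C(Br)C(=O)/C1=C\[C@@H]2OC(C)(C)O[C@@H]2CCCC(=O)OC | intermediate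
28 | methyl (5R,6S,7Z,12R,14Z,17Z)-10-bromo-5,6,12-trihydroxy-9-oxoprosta-7,10,14,17-tetraenoate | CC/C=C\C/C=C\C[C@@]1(O)C=C(Br)C(=O)/C1=C\[C@H](O)[C@H](O)CCCC(=O)OC | target

**Totals**
Total step count: 19. Longest linear sequence: 13 steps (steps 7–19, from 10).

**Three steps most likely to fail, with fallbacks**

Step 15 (epoxide to bromo enone). HBr may add to the skipped diene, or the bromohydrin may not dehydrate cleanly. The fallback leaves the epoxide path: it sets out from 20 and comes back at 24. Silylation of 20 with N-(trimethylsilyl)imidazole gives (4S)-4-[(2Z,5Z)-octa-2,5-dien-1-yl]-4-[(trimethylsilyl)oxy]cyclopent-2-en-1-one F1. Conjugate addition of bromotrimethylsilane (CH2Cl2, −78 °C) gives the β-bromo silyl enol ether (4S)-3-bromo-4-[(2Z,5Z)-octa-2,5-dien-1-yl]-1,4-bis[(trimethylsilyl)oxy]cyclopent-1-ene F2. NBS (THF, −78 °C) brominates only the enol ether, which is far more nucleophilic than the isolated alkenes, to give (4S)-2,3-dibromo-4-[(2Z,5Z)-octa-2,5-dien-1-yl]-4-[(trimethylsilyl)oxy]cyclopentan-1-one F3. Et3N then eliminates the β-bromide to give 24.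

Step 17 (boron aldol). Soft enolisation of the α-bromo dienone may be unclean, or the anti selectivity may be low. The fallback replaces the metal enolate by a Mukaiyama aldol: it sets out from 24 and comes back at 26. TMSOTf/Et3N (CH2Cl2, −78 °C) gives the silyl dienol ether {[(3S)-5-bromo-3-[(2Z,5Z)-octa-2,5-dien-1-yl]-3-[(trimethylsilyl)oxy]cyclopenta-1,4-dien-1-yl]oxy}trimethylsilane F4. This is combined with 6 under BF3·OEt2 (CH2Cl2, −78 °C), and the 7,8-anti adduct 26 is separated from its syn isomers by chromatography.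

Step 18 (Z-selective dehydration). The elimination may lose stereospecificity through an E1cB pathway and give the 7E isomer. The fallback gives up stereospecific dehydration: it sets out from 26 and comes back at 27. MsCl/Et3N gives the C7 methanesulfonate of 26 F5. DBU-induced E1cB elimination gives 27 together with its (7E) isomer, methyl 4-[(4R,5S)-5-{(E)-[(5R)-3-bromo-5-[(2Z,5Z)-octa-2,5-dien-1-yl]-2-oxo-5-[(trimethylsilyl)oxy]cyclopent-3-en-1-ylidene]methyl}-2,2-dimethyl-1,3-dioxolan-4-yl]butanoate F6. F6 is isomerised photochemically (350 nm, benzene, Pyrex) to the E/Z photostationary mixture; 27 is separated by chromatography and F6 is recycled.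

**Further compounds**
F1 | step 15 | (4S)-4-[(2Z,5Z)-octa-2,5-dien-1-yl]-4-[(trimethylsilyl)oxy]cyclopent-2-en-1-one | CC/C=C\C/C=C\C[C@@]1(O[Si](C)(C)C)C=CC(=O)C1
F2 | step 15 | (4S)-3-bromo-4-[(2Z,5Z)-octa-2,5-dien-1-yl]-1,4-bis[(trimethylsilyl)oxy]cyclopent-1-ene (C3 epimer mixture) | CC/C=C\C/C=C\C[C@@]1(O[Si](C)(C)C)C(Br)C=C(O[Si](C)(C)C)C1
F3 | step 15 | (4S)-2,3-dibromo-4-[(2Z,5Z)-octa-2,5-dien-1-yl]-4-[(trimethylsilyl)oxy]cyclopentan-1-one (C2/C3 diastereomer mixture) | CC/C=C\C/C=C\C[C@@]1(O[Si](C)(C)C)C(Br)C(Br)C(=O)C1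
F4 | step 17 | {[(3S)-5-bromo-3-[(2Z,5Z)-octa-2,5-dien-1-yl]-3-[(trimethylsilyl)oxy]cyclopenta-1,4-dien-1-yl]oxy}trimethylsilane | CC/C=C\C/C=C\C[C@@]1(O[Si](C)(C)C)C=C(Br)C(O[Si](C)(C)C)=C1
F5 | step 18 | C7 methanesulfonate of 26 | CC/C=C\C/C=C\C[C@@]1(O[Si](C)(C)C)C=C(Br)C(=O)[C@@H]1[C@@H](OS(C)(=O)=O)[C@@H]2OC(C)(C)O[C@@H]2CCCC(=O)OC
F6 | step 18 | methyl 4-[(4R,5S)-5-{(E)-[(5R)-3-bromo-5-[(2Z,5Z)-octa-2,5-dien-1-yl]-2-oxo-5-[(trimethylsilyl)oxy]cyclopent-3-en-1-ylidene]methyl}-2,2-dimethyl-1,3-dioxolan-4-yl]butanoate | CC/C=C\C/C=C\C[C@@]1(O[Si](C)(C)C)C=C(Br)C(=O)/C1=C/[C@@H]2OC(C)(C)O[C@@H]2CCCC(=O)OC
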